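**Retrosynthetic overview**
1. Target ⇒ its bis-O-TBS ether (last step: fluoride removal of two aryl silyl groups).
2. Exocyclic C=C ⇒ aldol condensation of an (R)-4-(arylmethyl)oxolan-2-one with O-TBS-syringaldehyde; E geometry from E1cB elimination.
3. Lactone O–CH2 bond ⇒ enantioselective oxygen insertion (Baeyer–Villiger desymmetrisation) into a prochiral 3-(arylmethyl)cyclobutanone; this makes the ring C–O bond and the only stereocentre.
4. Cyclobutanone ⇒ dichloroketene [2+2] on O-TBS-eugenol, then zinc dechlorination.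
5. Ring order: cyclobutanone first, then ring expansion to the γ-lactone; both arenes are bought (eugenol, syringaldehyde).

Assumption: the SMILES is read as (4R) and (E); the hand of the step-4 catalyst that gives (R) is not predictable and is fixed by one test run (both antipodes come from (R)- or (S)-BINOL). TBS = tert-butyldimethylsilyl, TBSO = its oxy group.

**Route**

Step 1
Reactants: 1 eugenol (4-allyl-2-methoxyphenol)
Product: 2 tert-butyl(4-allyl-2-methoxyphenoxy)dimethylsilane (O-TBS-eugenol)
Conditions: TBSCl, imidazole, DMF, rt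
Reagents that add atoms: tert-butyldimethylsilyl chloride, CC(C)(C)[Si](C)(C)Cl
Why: Imidazole-promoted O-silylation masks the phenol, which would otherwise be acylated in step 2 and consume base in step 6; no stereocentre is involved.

Step 2
Reactants: 2 O-TBS-eugenol
Product: 3 rac-2,2-dichloro-3-{[4-(TBSO)-3-methoxyphenyl]methyl}cyclobutan-1-one
Conditions: Cl3CCOCl, Zn–Cu, Et2O/DME, 25–35 °C
Reagents that add atoms: trichloroacetyl chloride, ClC(Cl)(Cl)C(Cl)=O (delivers dichloroketene)
Why: Ketene–alkene [2+2] cycloaddition of in situ dichloroketene is regioselective for terminal alkenes (C=O carbon to the CH2 end) and precedented for allylarenes, DME ties up ZnCl2 so the aryl silyl ether survives, and the ring stereocentre forms racemic but is made prochiral again in step 3.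

Step 3
Reactants: 3 rac-2,2-dichlorocyclobutanone
Product: 5 3-{[4-(TBSO)-3-methoxyphenyl]methyl}cyclobutan-1-one (achiral and prochiral), via monochloro ketone 4 (not isolated)
Conditions: Zn dust, AcOH, rt → 40 °C
Reagents that add atoms: none
Why: Zinc/acetic acid reductive dehalogenation of the α,α-dichloroketone removes the chlorines one at a time through zinc enolates and leaves a mirror-symmetric 3-substituted cyclobutanone with the aryl silyl ether untouched.

Step 4
Reactants: 5 prochiral cyclobutanone
Product: 7 (4R)-4-{[4-(TBSO)-3-methoxyphenyl]methyl}oxolan-2-one, via Criegee adduct 6 (not isolated)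
Conditions: confined chiral imidodiphosphoric acid built from two 3,3'-bis(2,4,6-triethylphenyl)-BINOL units (5 mol %, hand chosen to give R), 30 % aq H2O2 (1.5 equiv), CHCl3, −40 °C
Reagents that add atoms: hydrogen peroxide, OO
Why: Proposed new method: the confined acid H-bonds both ketone and H2O2 and holds Criegee adduct 6 in its narrow chiral cleft with the arylmethyl group pointing out of the opening, so only one of the two enantiotopic ring CH2 groups can lie antiperiplanar to the O–O bond and migrate, which forms the lactone C–O bond and turns the prochiral ring carbon into the (R)-stereocentre, with four-ring strain release making the reaction fast and chemoselective over the electron-rich arene at −40 °C; the closest known reactions are the chiral phosphoric acid/H2O2 Baeyer–Villiger desymmetrisation of 3-arylcyclobutanones (less selective for flexible 3-benzyl groups) and confined-acid activation of H2O2 in asymmetric sulfoxidation.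

Step 5
Reactants: 8 syringaldehyde (4-hydroxy-3,5-dimethoxybenzaldehyde)
Product: 9 4-(TBSO)-3,5-dimethoxybenzaldehyde
Conditions: TBSCl, imidazole, DMF, rt
Reagents that add atoms: tert-butyldimethylsilyl chloride, CC(C)(C)[Si](C)(C)Cl
Why: Imidazole-promoted O-silylation prevents formation of the phenoxide, which would deactivate the aldehyde towards enolate addition.

Step 6
Reactants: 7 (4R)-lactone; 9 O-TBS-syringaldehyde
Product: 13 (3E,4R)-3-{[4-(TBSO)-3,5-dimethoxyphenyl]methylidene}-4-{[4-(TBSO)-3-methoxyphenyl]methyl}oxolan-2-one, via lithium enolate 10 (not isolated), via lithium aldolate 11 (not isolated), via aldol acetate 12 (not isolated)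
Conditions: LDA (1.1 equiv), THF, −78 °C; 9, −78 °C; Ac2O (1.3 equiv), −78 → 0 °C; DBU (3 equiv), rt
Reagents that add atoms: lithium diisopropylamide, [Li+].CC(C)[N-]C(C)C (its lithium sits in 10 and 11 only); acetic anhydride, CC(=O)OC(C)=O (its acetyl sits in 12 only)
Why: Aldol condensation in which the lithium enolate adds to the aldehyde anti to the C4 substituent, the aldolate is acetylated in the flask and DBU-induced E1cB elimination gives the thermodynamically favoured (E)-benzylidene lactone (aryl trans to C=O) from either carbinol epimer, while the non-acidic C4 stereocentre is not touched.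

Step 7
Reactants: 13 bis-TBS (3E,4R)-benzylidene lactone
Product: 14 (3E,4R)-3-[(4-hydroxy-3,5-dimethoxyphenyl)methylidene]-4-[(4-hydroxy-3-methoxyphenyl)methyl]oxolan-2-one (target)
Conditions: TBAF/AcOH (1:1, 2.5 equiv), THF, 0 °C
Reagents that add atoms: none
Why: Fluoride-induced desilylation cleaves both aryl Si–O bonds, and the acetic acid buffer keeps the lactone, the alkene geometry and C4 unaffected.

**Compound list**
1 | eugenol (4-allyl-2-methoxyphenol) | C=CCc1ccc(O)c(OC)c1 | starting material
2 | tert-butyl(4-allyl-2-methoxyphenoxy)dimethylsilane | C=CCc1ccc(O[Si](C)(C)C(C)(C)C)c(OC)c1 | intermediate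
3 | rac-2,2-dichloro-3-{[4-(TBSO)-3-methoxyphenyl]methyl}cyclobutan-1-one | COc1cc(CC2CC(=O)C2(Cl)Cl)ccc1O[Si](C)(C)C(C)(C)C | intermediate
4 | 2-chloro-3-{[4-(TBSO)-3-methoxyphenyl]methyl}cyclobutan-1-one (stereoisomer mixture) | COc1cc(CC2CC(=O)C2Cl)ccc1O[Si](C)(C)C(C)(C)C | intermediate (not isolated)
5 | 3-{[4-(TBSO)-3-methoxyphenyl]methyl}cyclobutan-1-one (achiral, prochiral) | COc1cc(CC2CC(=O)C2)ccc1O[Si](C)(C)C(C)(C)C | intermediate
6 | 1-hydroperoxy-3-{[4-(TBSO)-3-methoxyphenyl]methyl}cyclobutan-1-ol (Criegee adduct) | COc1cc(CC2CC(O)(OO)C2)ccc1O[Si](C)(C)C(C)(C)C | intermediate (not isolated)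
7 | (4R)-4-{[4-(TBSO)-3-methoxyphenyl]methyl}oxolan-2-one | COc1cc(C[C@H]2COC(=O)C2)ccc1O[Si](C)(C)C(C)(C)C | intermediate
8 | syringaldehyde | COc1cc(C=O)cc(OC)c1O | starting material
9 | 4-(TBSO)-3,5-dimethoxybenzaldehyde | COc1cc(C=O)cc(OC)c1O[Si](C)(C)C(C)(C)C | intermediate
10 | lithium enolate of 7 (lithium (R)-4-(arylmethyl)-4,5-dihydrofuran-2-olate) | COc1cc(C[C@H]2COC([O-])=C2)ccc1O[Si](C)(C)C(C)(C)C.[Li+] | intermediate (not isolated)
11 | lithium (3S,4R)-aldolate, 3,4-trans, both carbinol epimers | COc1cc(C[C@H]2COC(=O)[C@@H]2C([O-])c2cc(OC)c(O[Si](C)(C)C(C)(C)C)c(OC)c2)ccc1O[Si](C)(C)C(C)(C)C.[Li+] | intermediate (not isolated)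
12 | (3S,4R)-3-{acetoxy[4-(TBSO)-3,5-dimethoxyphenyl]methyl}-4-{[4-(TBSO)-3-methoxyphenyl]methyl}oxolan-2-one, both carbinol epimers | COc1cc(C[C@H]2COC(=O)[C@@H]2C(OC(C)=O)c2cc(OC)c(O[Si](C)(C)C(C)(C)C)c(OC)c2)ccc1O[Si](C)(C)C(C)(C)C | intermediate (not isolated)
13 | (3E,4R)-3-{[4-(TBSO)-3,5-dimethoxyphenyl]methylidene}-4-{[4-(TBSO)-3-methoxyphenyl]methyl}oxolan-2-one | COc1cc(C[C@H]2COC(=O)/C2=C/c2cc(OC)c(O[Si](C)(C)C(C)(C)C)c(OC)c2)ccc1O[Si](C)(C)C(C)(C)C | intermediate
14 | (3E,4R)-3-[(4-hydroxy-3,5-dimethoxyphenyl)methylidene]-4-[(4-hydroxy-3-methoxyphenyl)methyl]oxolan-2-one | COc1cc(C[C@H]2COC(=O)/C2=C/c2cc(OC)c(O)c(OC)c2)ccc1O | target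

**Step count and risks**
Total steps: 7 (step 6 is one pot). Longest linear sequence: 6 (steps 1, 2, 3, 4, 6, 7 from eugenol); step 5 is a one-step branch.

Most likely to fail:

1. Step 4 (the proposed new Baeyer–Villiger desymmetrisation). The risk is insufficient ee with the flexible arylmethyl group, or a slow reaction in the confined pocket. The fallback uses known chemistry, sets out from 5 and comes back at 7. Enantioselective deprotonation of 5 with a C2-symmetric chiral lithium amide (lithium bis(1-phenylethyl)amide, hand chosen for the R series) with in situ TMSCl at −100 °C gives the (R)-silyl enol ether F1. Ozonolysis in CH2Cl2/MeOH at −78 °C gives the aldehyde acid F2, which is reduced at once in the same flask with NaBH4 to the hydroxy acid F3, so the α-branched aldehyde cannot epimerise. Acidification lactonises F3 to 7.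

2. Step 2 (dichloroketene [2+2]). The risk is a moderate yield, through ketene oligomerisation or ZnCl2-promoted acylation of the electron-rich ring or the silyl ether. The fallback sets out from 2 and comes back at 5, bypassing 3 and 4. Keteniminium [2+2] cycloaddition (N,N-dimethylacetamide, Tf2O, 2,4,6-collidine, 1,2-dichloroethane, reflux) gives the cyclobutaniminium triflate F4, which aqueous NaHCO3 hydrolyses to 5 without zinc salts or a dechlorination.

3. Step 6 (one-pot aldol condensation). The risks are retro-aldol before acetylation, some Z isomer, and partial loss of aryl TBS under DBU. The fallback sets out from 7 and comes back at 13. LDA then ClP(O)(OEt)2 gives the enol phosphate F5; a second equivalent of LDA induces the 1,3-phosphoryl shift to the α-phosphono lactone F6. Horner–Wadsworth–Emmons olefination of F6 with aldehyde 9 (KOtBu, THF, 0 °C) gives 13, mainly E.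

**Further compounds**
F1 | step 4 | (R)-tert-butyl{2-methoxy-4-[(3-trimethylsilyloxycyclobut-2-en-1-yl)methyl]phenoxy}dimethylsilane (silyl enol ether) | COc1cc(C[C@H]2C=C(O[Si](C)(C)C)C2)ccc1O[Si](C)(C)C(C)(C)C
F2 | step 4 | (R)-3-formyl-4-[4-(TBSO)-3-methoxyphenyl]butanoic acid (aldehyde acid) | COc1cc(C[C@H](CC(=O)O)C=O)ccc1O[Si](C)(C)C(C)(C)C
F3 | step 4 | (R)-3-(hydroxymethyl)-4-[4-(TBSO)-3-methoxyphenyl]butanoic acid (hydroxy acid) | COc1cc(C[C@H](CC(=O)O)CO)ccc1O[Si](C)(C)C(C)(C)C
F4 | step 2 | N,N-dimethyl-3-{[4-(TBSO)-3-methoxyphenyl]methyl}cyclobutan-1-iminium triflate | COc1cc(CC2CC(=[N+](C)C)C2)ccc1O[Si](C)(C)C(C)(C)C.[O-]S(=O)(=O)C(F)(F)F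
F5 | step 6 | diethyl (R)-4-{[4-(TBSO)-3-methoxyphenyl]methyl}-4,5-dihydrofuran-2-yl phosphate (enol phosphate) | COc1cc(C[C@H]2COC(OP(=O)(OCC)OCC)=C2)ccc1O[Si](C)(C)C(C)(C)C
F6 | step 6 | diethyl (4-{[4-(TBSO)-3-methoxyphenyl]methyl}-2-oxooxolan-3-yl)phosphonate (C3 epimers; C4 arranged as in 7, 4S by CIP) | COc1cc(C[C@H]2COC(=O)C2P(=O)(OCC)OCC)ccc1O[Si](C)(C)C(C)(C)C
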